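**Retrosynthetic overview**
- C11=C12 is cut by a Wittig reaction between a furanoid C15 phosphonium salt and the C25 aldehyde apo-12′-lycopenal. The aldehyde comes from pseudoionone (vinyl Grignard, PPh3·HBr) and the C10 dialdehyde.
- The C15 salt comes from a bicyclic keto ester: bulky-hydride reduction sets C3, then ester reduction and Appel/PPh3.
- Both rings form in one Lewis-acid cascade of an acyclic enone–allene silyl ether. The C1–C6 bond (cyclohexanone) forms first and the O–C5 bond (2,5-dihydrofuran) follows at once, anti across the allene, so the allene axis and C8 fix C5.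
- The enone–allene comes from a Johnson–Claisen rearrangement of a propargylic alcohol (centre to axis) and a Weinreb/Grignard sequence. The alcohol comes from a proline anti-aldol of silyloxyacetone with but-2-ynal, then a Wittig reaction.

Assumption: commercial pseudoionone is used as its (3E,5E) isomer (main component, enriched by distillation).

**Step 1**
Reactants: 1 1-[(tert-butyldimethylsilyl)oxy]propan-2-one; 2 but-2-ynal
Product: 3 (3S,4S)-3-[(tert-butyldimethylsilyl)oxy]-4-hydroxyhept-5-yn-2-one (anti)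
Conditions: L-proline (30 mol %), 1 (3 equiv), DMSO, 4 °C
Reagents that add atoms: none
Why: Proline enamine aldol reaction: the E-enamine on the oxygenated side of 1 adds to the non-enolisable ynal through the chair (Houk–List) transition state, setting both centres as the anti-(3S,4S) pair under catalyst control.

**Step 2**
Reactants: 3 (3S,4S)-3-[(tert-butyldimethylsilyl)oxy]-4-hydroxyhept-5-yn-2-one
Product: 4 tert-butyl (2E,4R,5S)-4-[(tert-butyldimethylsilyl)oxy]-5-hydroxy-3-methyloct-2-en-6-ynoate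
Conditions: Ph3P=CHCO2t-Bu, toluene, 90 °C
Reagents that add atoms: tert-butyl (triphenylphosphoranylidene)acetate, CC(C)(C)OC(=O)C=P(c1ccccc1)(c1ccccc1)c1ccccc1
Why: Wittig olefination of the activated α-silyloxy ketone with a stabilised ylide under neutral conditions puts the ester trans to the bulky C4 branch (2E) without touching the two carbinol centres (only the CIP label at C4 changes).

**Step 3**
Reactants: 4 tert-butyl (2E,4R,5S)-4-[(tert-butyldimethylsilyl)oxy]-5-hydroxy-3-methyloct-2-en-6-ynoate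
Product: 5 1-tert-butyl 9-ethyl (2E,4S,Ra)-4-[(tert-butyldimethylsilyl)oxy]-3,7-dimethylnona-2,5,6-trienedioate (allene C5=C6=C7, axis Ra = M)
Conditions: MeC(OEt)3, EtCO2H (cat.), xylene, 135 °C, EtOH distilled off
Reagents that add atoms: triethyl orthoacetate, CC(OCC)(OCC)OCC
Why: Johnson orthoester Claisen rearrangement of the secondary propargylic alcohol: the suprafacial [3,3] shift makes the C–C bond at the alkyne terminus on the face the C–O bond leaves, so the (5S) carbinol centre is transferred completely into the Ra allene axis.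

**Step 4**
Reactants: 5 1-tert-butyl 9-ethyl (2E,4S,Ra)-4-[(tert-butyldimethylsilyl)oxy]-3,7-dimethylnona-2,5,6-trienedioate
Product: 7 tert-butyl (2E,4S,Ra)-4-[(tert-butyldimethylsilyl)oxy]-3,7,11-trimethyl-9-oxododeca-2,5,6,10-tetraenoate, via Weinreb amide 6 (not isolated)
Conditions: MeNHOMe·HCl, i-PrMgCl, THF, −20 °C; then Me2C=CHMgBr, −20 → 0 °C; aq. NH4Cl
Reagents that add atoms: N,O-dimethylhydroxylamine hydrochloride, CNOC.Cl (atoms kept in 6 only); 2-methylprop-1-enylmagnesium bromide, CC(C)=C[Mg]Br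
Why: Ester-to-Weinreb amidation with ClMgN(OMe)Me is selective for the unhindered saturated ethyl ester over the conjugated tert-butyl ester, and Grignard addition to the Weinreb amide stops at the ketone through the chelated tetrahedral intermediate.

**Step 5 (key step)**
Reactants: 7 tert-butyl (2E,4S,Ra)-4-[(tert-butyldimethylsilyl)oxy]-3,7,11-trimethyl-9-oxododeca-2,5,6,10-tetraenoate
Product: 8 tert-butyl (2E)-3-[(2S,7aR)-4,4,7a-trimethyl-6-oxo-2,4,5,6,7,7a-hexahydro-1-benzofuran-2-yl]but-2-enoate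
Conditions: Me2AlCl (2.5 equiv), CH2Cl2, −78 → −30 °C; then 1 M HCl
Reagents that add atoms: none
Why: Proposed new method: Me2AlCl activates the β,β-dimethyl enone, its β-carbon is attacked 6-endo by the central allene carbon through the π-bond of the methyl-bearing terminus (from the side of the allenic H), and the tertiary cation that develops is captured on the opposite lobe by the silyl ether oxygen with loss of the silyl group, so the cyclohexanone and the 2,5-dihydrofuran close in one anti addition across the allene and the Ra axis plus the 4S centre become the (2S,7aR) pair with the angular methyl cis to the side chain; the closest known reaction types are Lewis-acid-initiated enone cation–olefin cyclisations (Snider type) and the stereospecific anti electrophile-induced 5-endo cyclisations of α-allenols (I+, PhSe+, Ag+, Au+) with axis-to-centre chirality transfer.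

**Step 6**
Reactants: 8 tert-butyl (2E)-3-[(2S,7aR)-4,4,7a-trimethyl-6-oxo-2,4,5,6,7,7a-hexahydro-1-benzofuran-2-yl]but-2-enoate
Product: 10 (2S,6S,7aR)-2-[(2E)-4-hydroxybut-2-en-2-yl]-4,4,7a-trimethyl-2,4,5,6,7,7a-hexahydro-1-benzofuran-6-ol, via hydroxy ester 9 (not isolated)
Conditions: LiBH(s-Bu)3, THF, −78 °C; then i-Bu2AlH, −78 → 0 °C; aq. potassium sodium tartrate
Reagents that add atoms: none
Why: Substrate-controlled ketone reduction: the bulky hydride attacks from the face opposite the two axial methyl groups (equatorial attack, as with 3,3,5-trimethylcyclohexanone) to give the axial 6S alcohol cis to the angular methyl, and i-Bu2AlH then reduces the enoate to the allylic alcohol.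

**Step 7**
Reactants: 10 (2S,6S,7aR)-2-[(2E)-4-hydroxybut-2-en-2-yl]-4,4,7a-trimethyl-2,4,5,6,7,7a-hexahydro-1-benzofuran-6-ol
Product: 12 {(2E)-3-[(2S,6S,7aR)-6-hydroxy-4,4,7a-trimethyl-2,4,5,6,7,7a-hexahydro-1-benzofuran-2-yl]but-2-en-1-yl}triphenylphosphonium bromide, via allylic bromide 11 (not isolated)
Conditions: CBr4, PPh3 (2.3 equiv), CH2Cl2, −20 °C → rt
Reagents that add atoms: carbon tetrabromide, BrC(Br)(Br)Br; triphenylphosphine, c1ccccc1P(c1ccccc1)c1ccccc1
Why: Appel bromination of the primary allylic alcohol (the hindered axial secondary alcohol is left) and SN2 quaternisation by the excess PPh3 give the Wittig salt without acid that could ionise the allylic C–O bonds of the dihydrofuran.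

**Step 8**
Reactants: 13 (3E,5E)-6,10-dimethylundeca-3,5,9-trien-2-one (pseudoionone)
Product: 14 (4E,6E)-3,7,11-trimethyldodeca-1,4,6,10-tetraen-3-ol (racemic carbinol)
Conditions: CH2=CHMgBr, THF, −20 → 0 °C
Reagents that add atoms: vinylmagnesium bromide, C=C[Mg]Br
Why: 1,2-Addition of the vinyl Grignard reagent to the dienone carbonyl gives the tertiary vinyl carbinol, whose stereocentre is lost in the next step.

**Step 9**
Reactants: 14 (4E,6E)-3,7,11-trimethyldodeca-1,4,6,10-tetraen-3-ol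
Product: 15 [(2E,4E,6E)-3,7,11-trimethyldodeca-2,4,6,10-tetraen-1-yl]triphenylphosphonium bromide
Conditions: PPh3·HBr, MeOH, rt; crystallise (EtOAc)
Reagents that add atoms: triphenylphosphine hydrobromide, [Br-].[PH+](c1ccccc1)(c1ccccc1)c1ccccc1
Why: Acid-mediated allylic transposition (SN1′/SN2′) of the tertiary vinyl carbinol by PPh3 is the standard entry to C15 Wittig salts, and crystallisation gives the 2E salt.

**Step 10**
Reactants: 15 [(2E,4E,6E)-3,7,11-trimethyldodeca-2,4,6,10-tetraen-1-yl]triphenylphosphonium bromide; 16 (2E,4E,6E)-2,7-dimethylocta-2,4,6-trienedial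
Product: 18 (2E,4E,6E,8E,10E,12E,14E)-2,7,11,15,19-pentamethylicosa-2,4,6,8,10,12,14,18-octaenal (apo-12′-lycopenal), via 8Z-aldehyde 17 (not isolated)
Conditions: 16 (2 equiv), NaOMe, MeOH/CH2Cl2, −10 °C → rt; then I2 (cat.), CH2Cl2, daylight, rt
Reagents that add atoms: none
Why: Wittig olefination of one formyl group of the dialdehyde (used in excess; the mono-adduct is less electrophilic) followed by iodine-catalysed Z→E equilibration of the new disubstituted double bond.

**Step 11**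
Reactants: 12 {(2E)-3-[(2S,6S,7aR)-6-hydroxy-4,4,7a-trimethyl-2,4,5,6,7,7a-hexahydro-1-benzofuran-2-yl]but-2-en-1-yl}triphenylphosphonium bromide; 18 apo-12′-lycopenal
Product: 20 (3S,5R,8S)-5,8-epoxy-5,8-dihydro-β,ψ-caroten-3-ol (all-E; the target), via 11Z-isomer 19 (not isolated)
Conditions: NaOMe, MeOH/CH2Cl2, 0 °C → rt; then EtOH/heptane, reflux; crystallise
Reagents that add atoms: none
Why: Wittig olefination forms C11=C12 and thermal isomerisation of the unhindered 11Z bond with crystallisation gives the all-E polyene, the three stereocentres set in steps 5 and 6 being untouched.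

**Compound list**
1 | 1-[(tert-butyldimethylsilyl)oxy]propan-2-one | CC(=O)CO[Si](C)(C)C(C)(C)C | starting material
2 | but-2-ynal | CC#CC=O | starting material
3 | (3S,4S)-3-[(tert-butyldimethylsilyl)oxy]-4-hydroxyhept-5-yn-2-one | CC#C[C@H](O)[C@H](O[Si](C)(C)C(C)(C)C)C(C)=O | intermediate
4 | tert-butyl (2E,4R,5S)-4-[(tert-butyldimethylsilyl)oxy]-5-hydroxy-3-methyloct-2-en-6-ynoate | CC#C[C@H](O)[C@H](O[Si](C)(C)C(C)(C)C)/C(C)=C/C(=O)OC(C)(C)C | intermediate
5 | 1-tert-butyl 9-ethyl (2E,4S,Ra)-4-[(tert-butyldimethylsilyl)oxy]-3,7-dimethylnona-2,5,6-trienedioate | CCOC(=O)CC(C)=[C@]=C([H])[C@H](O[Si](C)(C)C(C)(C)C)/C(C)=C/C(=O)OC(C)(C)C | intermediate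
6 | tert-butyl (2E,4S,Ra)-4-[(tert-butyldimethylsilyl)oxy]-9-[methoxy(methyl)amino]-3,7-dimethyl-9-oxonona-2,5,6-trienoate | CON(C)C(=O)CC(C)=[C@]=C([H])[C@H](O[Si](C)(C)C(C)(C)C)/C(C)=C/C(=O)OC(C)(C)C | intermediate
7 | tert-butyl (2E,4S,Ra)-4-[(tert-butyldimethylsilyl)oxy]-3,7,11-trimethyl-9-oxododeca-2,5,6,10-tetraenoate | CC(C)=CC(=O)CC(C)=[C@]=C([H])[C@H](O[Si](C)(C)C(C)(C)C)/C(C)=C/C(=O)OC(C)(C)C | intermediate
8 | tert-butyl (2E)-3-[(2S,7aR)-4,4,7a-trimethyl-6-oxo-2,4,5,6,7,7a-hexahydro-1-benzofuran-2-yl]but-2-enoate | CC(C)(C)OC(=O)/C=C(\C)[C@@H]1C=C2C(C)(C)CC(=O)C[C@@]2(C)O1 | intermediate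
9 | tert-butyl (2E)-3-[(2S,6S,7aR)-6-hydroxy-4,4,7a-trimethyl-2,4,5,6,7,7a-hexahydro-1-benzofuran-2-yl]but-2-enoate | CC(C)(C)OC(=O)/C=C(\C)[C@@H]1C=C2C(C)(C)C[C@H](O)C[C@@]2(C)O1 | intermediate
10 | (2S,6S,7aR)-2-[(2E)-4-hydroxybut-2-en-2-yl]-4,4,7a-trimethyl-2,4,5,6,7,7a-hexahydro-1-benzofuran-6-ol | OC/C=C(\C)[C@@H]1C=C2C(C)(C)C[C@H](O)C[C@@]2(C)O1 | intermediate
11 | (2S,6S,7aR)-2-[(2E)-4-bromobut-2-en-2-yl]-4,4,7a-trimethyl-2,4,5,6,7,7a-hexahydro-1-benzofuran-6-ol | BrC/C=C(\C)[C@@H]1C=C2C(C)(C)C[C@H](O)C[C@@]2(C)O1 | intermediate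
12 | {(2E)-3-[(2S,6S,7aR)-6-hydroxy-4,4,7a-trimethyl-2,4,5,6,7,7a-hexahydro-1-benzofuran-2-yl]but-2-en-1-yl}triphenylphosphonium bromide | c1ccccc1[P+](c1ccccc1)(c1ccccc1)C/C=C(\C)[C@@H]1C=C2C(C)(C)C[C@H](O)C[C@@]2(C)O1.[Br-] | intermediate
13 | (3E,5E)-6,10-dimethylundeca-3,5,9-trien-2-one (pseudoionone) | CC(C)=CCC/C(C)=C/C=C/C(C)=O | starting material
14 | (4E,6E)-3,7,11-trimethyldodeca-1,4,6,10-tetraen-3-ol (racemic) | CC(C)=CCC/C(C)=C/C=C/C(C)(O)C=C | intermediate
15 | [(2E,4E,6E)-3,7,11-trimethyldodeca-2,4,6,10-tetraen-1-yl]triphenylphosphonium bromide | CC(C)=CCC/C(C)=C/C=C/C(C)=C/C[P+](c1ccccc1)(c1ccccc1)c1ccccc1.[Br-] | intermediate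
16 | (2E,4E,6E)-2,7-dimethylocta-2,4,6-trienedial | O=C/C(C)=C/C=C/C=C(C)/C=O | starting material
17 | (2E,4E,6E,8Z,10E,12E,14E)-2,7,11,15,19-pentamethylicosa-2,4,6,8,10,12,14,18-octaenal | CC(C)=CCC/C(C)=C/C=C/C(C)=C/C=C\C(C)=C\C=C\C=C(C)\C=O | intermediate
18 | (2E,4E,6E,8E,10E,12E,14E)-2,7,11,15,19-pentamethylicosa-2,4,6,8,10,12,14,18-octaenal (apo-12′-lycopenal) | CC(C)=CCC/C(C)=C/C=C/C(C)=C/C=C/C(C)=C/C=C/C=C(C)/C=O | intermediate
19 | (3S,5R,8S,11Z)-5,8-epoxy-5,8-dihydro-β,ψ-caroten-3-ol | CC(C)=CCC/C(C)=C/C=C/C(C)=C/C=C/C(C)=C/C=C/C=C(C)/C=C\C=C(/C)[C@@H]1C=C2C(C)(C)C[C@H](O)C[C@@]2(C)O1 | intermediate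
20 | (3S,5R,8S)-5,8-epoxy-5,8-dihydro-β,ψ-caroten-3-ol, all-E (CNP0182031.1) | CC(C)=CCC/C(C)=C/C=C/C(C)=C/C=C/C(C)=C/C=C/C=C(C)/C=C/C=C(\C)[C@@H]1C=C2C(C)(C)C[C@H](O)C[C@@]2(C)O1 | target

**Step count**
Total: 11 steps. Longest linear sequence: 8 (steps 1–7 and 11); the ψ branch is steps 8–10.

**Steps most likely to fail, with fallbacks**

Step 5 (the double ring closure is untested; the vinylic C–C bond may not form, or the allene may simply hydroalkoxylate). The fallback sets out from 7 and comes back at 8, closing the rings one after the other with the same stereochemical logic. HF·pyridine (THF, 0 °C) removes the silyl group to give tert-butyl (2E,4S,Ra)-4-hydroxy-3,7,11-trimethyl-9-oxododeca-2,5,6,10-tetraenoate F4. N-Iodosuccinimide (CH2Cl2, 0 °C) closes the dihydrofuran by stereospecific anti iodoetherification to tert-butyl (2E)-3-[(2S,5R)-4-iodo-5-methyl-5-(4-methyl-2-oxopent-3-en-1-yl)-2,5-dihydrofuran-2-yl]but-2-enoate F5. The vinyl radical from F5 (Bu3SnH, AIBN, benzene, 80 °C, slow addition) then adds 6-endo to the enone β-carbon and gives 8.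

Step 1 (regioselectivity and anti selectivity of proline with a silyl-protected hydroxyacetone are uncertain). The fallback sets out from 1 and 2 and comes back at 4, using the better-precedented syn-aldol and inverting the propargylic centre. O-tert-butyl-D-threonine (primary-amine, Z-enamine catalysis; the enantiomer expected to give this adduct) yields (3S,4R)-3-[(tert-butyldimethylsilyl)oxy]-4-hydroxyhept-5-yn-2-one F1. The Wittig reaction of step 2 gives tert-butyl (2E,4R,5R)-4-[(tert-butyldimethylsilyl)oxy]-5-hydroxy-3-methyloct-2-en-6-ynoate F2. Mitsunobu inversion (4-nitrobenzoic acid, PPh3, diisopropyl azodicarboxylate, THF, 0 °C) gives tert-butyl (2E,4R,5S)-4-[(tert-butyldimethylsilyl)oxy]-3-methyl-5-[(4-nitrobenzoyl)oxy]oct-2-en-6-ynoate F3, and K2CO3 in MeOH at 0 °C releases 4.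

Step 11 (the ylide of 12 carries charge next to the allylic ring C–O bond and may open the dihydrofuran, or give poor E/Z). The fallback sets out from 10 and 18 and comes back at 20, with the polarity of the coupling reversed. MnO2 (CH2Cl2, rt) oxidises only the allylic alcohol of 10 to (2E)-3-[(2S,6S,7aR)-6-hydroxy-4,4,7a-trimethyl-2,4,5,6,7,7a-hexahydro-1-benzofuran-2-yl]but-2-enal F6. NaBH4 (EtOH, 0 °C) reduces 18 to (2E,4E,6E,8E,10E,12E,14E)-2,7,11,15,19-pentamethylicosa-2,4,6,8,10,12,14,18-octaen-1-ol F7, and PPh3·HBr (MeOH/CH2Cl2, rt) gives [(2E,4E,6E,8E,10E,12E,14E)-2,7,11,15,19-pentamethylicosa-2,4,6,8,10,12,14,18-octaen-1-yl]triphenylphosphonium bromide F8. Wittig reaction of F8 with F6 under base-free conditions (1,2-epoxybutane, EtOH, reflux), then thermal isomerisation and crystallisation, gives 20.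

**Further compounds**
F1 | step 1 | (3S,4R)-3-[(tert-butyldimethylsilyl)oxy]-4-hydroxyhept-5-yn-2-one | CC#C[C@@H](O)[C@H](O[Si](C)(C)C(C)(C)C)C(C)=O
F2 | step 1 | tert-butyl (2E,4R,5R)-4-[(tert-butyldimethylsilyl)oxy]-5-hydroxy-3-methyloct-2-en-6-ynoate | CC#C[C@@H](O)[C@H](O[Si](C)(C)C(C)(C)C)/C(C)=C/C(=O)OC(C)(C)C
F3 | step 1 | tert-butyl (2E,4R,5S)-4-[(tert-butyldimethylsilyl)oxy]-3-methyl-5-[(4-nitrobenzoyl)oxy]oct-2-en-6-ynoate | CC#C[C@H](OC(=O)c1ccc(cc1)[N+](=O)[O-])[C@H](O[Si](C)(C)C(C)(C)C)/C(C)=C/C(=O)OC(C)(C)C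
F4 | step 5 | tert-butyl (2E,4S,Ra)-4-hydroxy-3,7,11-trimethyl-9-oxododeca-2,5,6,10-tetraenoate | CC(C)=CC(=O)CC(C)=[C@]=C([H])[C@H](O)/C(C)=C/C(=O)OC(C)(C)C
F5 | step 5 | tert-butyl (2E)-3-[(2S,5R)-4-iodo-5-methyl-5-(4-methyl-2-oxopent-3-en-1-yl)-2,5-dihydrofuran-2-yl]but-2-enoate | CC(C)(C)OC(=O)/C=C(\C)[C@@H]1C=C(I)[C@@](C)(CC(=O)C=C(C)C)O1
F6 | step 11 | (2E)-3-[(2S,6S,7aR)-6-hydroxy-4,4,7a-trimethyl-2,4,5,6,7,7a-hexahydro-1-benzofuran-2-yl]but-2-enal | O=C/C=C(\C)[C@@H]1C=C2C(C)(C)C[C@H](O)C[C@@]2(C)O1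
F7 | step 11 | (2E,4E,6E,8E,10E,12E,14E)-2,7,11,15,19-pentamethylicosa-2,4,6,8,10,12,14,18-octaen-1-ol | CC(C)=CCC/C(C)=C/C=C/C(C)=C/C=C/C(C)=C/C=C/C=C(C)/CO
F8 | step 11 | [(2E,4E,6E,8E,10E,12E,14E)-2,7,11,15,19-pentamethylicosa-2,4,6,8,10,12,14,18-octaen-1-yl]triphenylphosphonium bromide | CC(C)=CCC/C(C)=C/C=C/C(C)=C/C=C/C(C)=C/C=C/C=C(C)/C[P+](c1ccccc1)(c1ccccc1)c1ccccc1.[Br-]
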